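**Retrosynthetic overview** (ring numbering: C1 quaternary with CH3 and homofarnesyl, C2 CH with hydroxypropyl, C3 alkylidene carbon, C4 and C5 CH2, C6 C(OH)CH3; homofarnesyl = (3E,7E)-4,8,12-trimethyltrideca-3,7,11-trien-1-yl)
1. Feature: the two functionalised ring carbons C3 and C6 are 1,4-related, so the single carbocycle is a masked 2,2,3-trisubstituted cyclohexane-1,4-dione in which the C4–C5 bond joins two carbons that are each alpha to one of these carbonyl groups.
2. Endgame from that dione: C3=C by dibromo-olefination, site-selective methylation and formylation; C6–CH3 by methyl addition.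
3. Key disconnection C4–C5: anodic coupling of the two enol silyl ethers of an acyclic 3,3,4-trisubstituted hexane-2,5-dione; this closes the only ring.
4. The diketone comes from a γ,δ-unsaturated acid (MeLi, then Wacker oxidation), made by an enantioselective Ireland–Claisen rearrangement that sets C1 and C2.
5. The Claisen substrate is the ester of geranylgeraniol with a 5-silyloxypentanoic acid from δ-valerolactone.

Key step: step 7

Assumption: with i-Pr2NEt in CH2Cl2 the (4S,5S)-bromodiazaborolidine of step 3 is taken to give the Z(O) boron ketene acetal and from it the (2S,3R) acid; if the sense of induction is the opposite one, the (4R,5R) reagent is used and nothing else changes.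

Step 1
Reactants: 1 δ-valerolactone (oxan-2-one)
Product: 5 5-(tert-butyldimethylsilyloxy)pentanoic acid, via sodium 5-hydroxypentanoate 2 (not isolated), via bis-silylated hydroxy acid 3 (not isolated), via potassium carboxylate 4 (not isolated)
Conditions: NaOH, H2O, 60 °C, evaporate; t-BuMe2SiCl, imidazole, DMF, rt; K2CO3, MeOH/THF/H2O, rt; aq KHSO4 to pH 4–5
Reagents that add atoms: sodium hydroxide, [Na+].[OH-]; tert-butyldimethylsilyl chloride, CC(C)(C)[Si](C)(C)Cl
Why: Lactone saponification, exhaustive silylation and selective solvolysis of the labile silyl ester (the silyl ether survives K2CO3 in aqueous methanol) is a standard sequence to ω-silyloxy acids.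

Step 2
Reactants: 5 5-(tert-butyldimethylsilyloxy)pentanoic acid; 6 (2E,6E,10E)-geranylgeraniol
Product: 7 (2E,6E,10E)-geranylgeranyl 5-(tert-butyldimethylsilyloxy)pentanoate
Conditions: DCC, DMAP (cat.), CH2Cl2, 0 °C to rt
Reagents that add atoms: none
Why: Steglich esterification joins an unhindered acid and a primary allylic alcohol under neutral conditions that leave the polyene and the silyl ether untouched.

Step 3
Reactants: 7 (2E,6E,10E)-geranylgeranyl 5-(tert-butyldimethylsilyloxy)pentanoate
Product: 10 (2S,3R,6E,10E)-2-[3-(tert-butyldimethylsilyloxy)propyl]-3-ethenyl-3,7,11,15-tetramethylhexadeca-6,10,14-trienoic acid, via Z(O) boron ketene acetal 8 (not isolated), via boron carboxylate 9 (not isolated)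
Conditions: (4S,5S)-2-bromo-1,3-bis[3,5-bis(trifluoromethyl)phenylsulfonyl]-4,5-diphenyl-1,3,2-diazaborolidine (1.3 equiv), i-Pr2NEt, CH2Cl2, −78 °C; then 4 °C, 48 h; aqueous work-up
Reagents that add atoms: none
Why: Enantioselective Ireland–Claisen rearrangement of a chiral boron ketene acetal: the Z(O) enolate and the (E)-allyl unit react through a chair in which the allyl terminus carries its methyl group axial and the long chain equatorial, which fixes the relative configuration of the quaternary C3 and the tertiary C2 (ring C1 and C2), and the C2-symmetric bis-sulfonamide on boron selects the enolate face and thereby the absolute configuration.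

Step 4
Reactants: 10 (2S,3R,6E,10E)-2-[3-(tert-butyldimethylsilyloxy)propyl]-3-ethenyl-3,7,11,15-tetramethylhexadeca-6,10,14-trienoic acid
Product: 13 (3S,4R,7E,11E)-3-[3-(tert-butyldimethylsilyloxy)propyl]-4-ethenyl-4,8,12,16-tetramethylheptadeca-7,11,15-trien-2-one, via lithium carboxylate 11 (not isolated), via dilithium 1,1-diolate 12 (not isolated)
Conditions: MeLi (3.5 equiv), Et2O, 0 °C to rt; inverse quench into cold aq NH4Cl
Reagents that add atoms: methyllithium, [Li]C
Why: Addition of methyllithium to a lithium carboxylate stops at the dilithium 1,1-diolate, which releases the methyl ketone only on the quench, so over-addition and epimerisation of the α-carbon are avoided.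

Step 5
Reactants: 13 (3S,4R,7E,11E)-3-[3-(tert-butyldimethylsilyloxy)propyl]-4-ethenyl-4,8,12,16-tetramethylheptadeca-7,11,15-trien-2-one
Product: 14 (3S,4S)-4-[3-(tert-butyldimethylsilyloxy)propyl]-3-homofarnesyl-3-methylhexane-2,5-dione
Conditions: PdCl2 (15 mol %), CuCl (1 equiv), O2 (1 atm), DMF/H2O 7:1, rt
Reagents that add atoms: water, O
Why: Tsuji–Wacker oxidation: divalent palladium binds only the monosubstituted alkene, water attacks its internal carbon (Markovnikov) and CuCl/O2 reoxidises the palladium, so the second acetyl group should form without touching the trisubstituted chain alkenes or the two stereocentres.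

Step 6
Reactants: 14 (3S,4S)-4-[3-(tert-butyldimethylsilyloxy)propyl]-3-homofarnesyl-3-methylhexane-2,5-dione
Product: 15 (3S,4S)-4-[3-(tert-butyldimethylsilyloxy)propyl]-3-homofarnesyl-3-methyl-2,5-bis(trimethylsilyloxy)hexa-1,5-diene
Conditions: 14 added to LiN(i-Pr)2 (2.6 equiv)/Me3SiCl (6 equiv), THF, −78 °C; pentane, filtration; used crude
Reagents that add atoms: chlorotrimethylsilane, C[Si](C)(C)Cl
Why: Kinetic enolate formation with in situ silylation: the hindered amide removes only acetyl methyl protons (C1 is quaternary, C2–H is a hindered methine), and each enolate is silylated before it can add to the other carbonyl group in an aldol closure.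

Step 7
Reactants: 15 (3S,4S)-4-[3-(tert-butyldimethylsilyloxy)propyl]-3-homofarnesyl-3-methyl-2,5-bis(trimethylsilyloxy)hexa-1,5-diene
Product: 16 (2S,3S)-3-[3-(tert-butyldimethylsilyloxy)propyl]-2-homofarnesyl-2-methylcyclohexane-1,4-dione
Conditions: undivided cell, reticulated vitreous carbon anode, Pt cathode, constant current (about 2.2 F/mol), LiClO4 (0.1 M), 2,6-lutidine, MeCN/i-PrOH 9:1, 0 °C
Reagents that add atoms: none
Why: At the carbon anode one silyl enol ether is oxidised to its radical cation, whose terminal CH2 bonds to the terminal CH2 of the second enol ether; a second electron is removed and both Me3Si groups pass to 2-propanol, leaving the 1,4-diketone while the cathode reduces protons to H2. The closest known reaction type is the intramolecular oxidative coupling of bis(silyl enol ethers) to 1,4-diketones, run anodically or with oxidants such as (NH4)2Ce(NO3)6 or Cu(OTf)2. The ring closes in a six-membered endo mode with both former enol carbons (C3 and C6) inside the ring, the 1,6-bonding of a 2,5-dioxygenated hexa-1,5-diene, so the radical and the cation that develop are each stabilised by oxygen. No stereocentre is formed, and C1 and C2 are spectators because C2–H is neither oxidised nor enolised in the lutidine-buffered medium. The step needs oxidation of the enol ethers in preference to the three trisubstituted chain alkenes, which the lower oxidation potential of silyl enol ethers and low-current-density electrolysis should secure, and it needs terminus-to-terminus bonding instead of capture by the nearest chain alkene, which the 1,4-disposition of the two enol ethers across C1–C2 and the higher nucleophilicity of an enol ether should secure. The positions of coupling are fixed beforehand by the regiodefined enol ethers of step 6.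

Step 8
Reactants: 16 (2S,3S)-3-[3-(tert-butyldimethylsilyloxy)propyl]-2-homofarnesyl-2-methylcyclohexane-1,4-dione
Product: 17 (2S,3S)-4-(dibromomethylidene)-3-[3-(tert-butyldimethylsilyloxy)propyl]-2-homofarnesyl-2-methylcyclohexan-1-one
Conditions: CBr4 (2 equiv), PPh3 (2 equiv), Zn dust (2 equiv), CH2Cl2, rt (ylide pre-formed); then 16, 40 °C
Reagents that add atoms: carbon tetrabromide, BrC(Br)(Br)Br
Why: Ramirez (Corey–Fuchs-type) dibromo-olefination: the bulky ylide Ph3P=CBr2 should attack the ring C3 carbonyl, whose α-carbon is tertiary, and leave the C6 carbonyl next to the quaternary C1 untouched, while zinc removes Ph3PBr2 so that the silyl ether survives.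

Step 9
Reactants: 17 (2S,3S)-4-(dibromomethylidene)-3-[3-(tert-butyldimethylsilyloxy)propyl]-2-homofarnesyl-2-methylcyclohexan-1-one
Product: 18 (2S,3S,4Z)-4-(1-bromoethylidene)-3-[3-(tert-butyldimethylsilyloxy)propyl]-2-homofarnesyl-2-methylcyclohexan-1-one
Conditions: MeZnCl (1.2 equiv), PdCl2(DPEphos) (5 mol %), THF, 0 °C to rt
Reagents that add atoms: methylzinc chloride, C[Zn]Cl
Why: Negishi cross-coupling: zerovalent palladium should insert into the C–Br bond on the C4 side, the less hindered one (the other bromine is pressed against C2 and its side chain), so the methyl group ends cis to C4 and the remaining bromine cis to C2, which fixes the alkene geometry; the ketone is inert to the organozinc.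

Step 10
Reactants: 18 (2S,3S,4Z)-4-(1-bromoethylidene)-3-[3-(tert-butyldimethylsilyloxy)propyl]-2-homofarnesyl-2-methylcyclohexan-1-one
Product: 19 (1S,2S,3S,4Z)-4-(1-bromoethylidene)-3-[3-(tert-butyldimethylsilyloxy)propyl]-2-homofarnesyl-1,2-dimethylcyclohexan-1-ol
Conditions: MeLi/CeCl3 (2 equiv), THF, −78 °C; aq NH4Cl
Reagents that add atoms: methyllithium, [Li]C
Why: 1,2-Addition of an organocerium reagent (little enolisation, no bromine–metal exchange): A(1,3) strain between the vinylic bromine and the C2 side chain holds that chain axial, so the face of the C6 carbonyl syn to it is blocked by a 1,3-diaxial contact and the methyl group should enter anti to the side chain, giving C6 with CH3 cis to the homofarnesyl group and OH cis to the C2 side chain.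

Step 11
Reactants: 19 (1S,2S,3S,4Z)-4-(1-bromoethylidene)-3-[3-(tert-butyldimethylsilyloxy)propyl]-2-homofarnesyl-1,2-dimethylcyclohexan-1-ol
Product: 22 (2Z)-2-[(2R,3S,4S)-2-[3-(tert-butyldimethylsilyloxy)propyl]-4-hydroxy-3-homofarnesyl-3,4-dimethylcyclohexylidene]propanal, via lithium alkoxide 20 (not isolated), via alkenyllithium 21 (not isolated)
Conditions: t-BuLi (3.3 equiv), THF, −78 °C; then DMF, −78 to 0 °C; aq NH4Cl
Reagents that add atoms: N,N-dimethylformamide, CN(C)C=O
Why: Bromine–lithium exchange (the first equivalent of t-BuLi forms the alkoxide) gives a configurationally stable alkenyllithium that is formylated by DMF with retention, which places CHO cis to C2 (Z).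

Step 12
Reactants: 22 (2Z)-2-[(2R,3S,4S)-2-[3-(tert-butyldimethylsilyloxy)propyl]-4-hydroxy-3-homofarnesyl-3,4-dimethylcyclohexylidene]propanal
Product: 23 iridal, (2Z)-2-[(2R,3S,4S)-4-hydroxy-2-(3-hydroxypropyl)-3-homofarnesyl-3,4-dimethylcyclohexylidene]propanal
Conditions: HF·pyridine, pyridine, THF, 0 °C
Reagents that add atoms: none
Why: Fluoride-mediated desilylation under buffered, weakly acidic conditions removes the primary silyl ether without base-induced dienolate formation, which would isomerise the enal or epimerise C2.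

**Compound list**
1 | δ-valerolactone (oxan-2-one) | O=C1CCCCO1 | starting material
2 | sodium 5-hydroxypentanoate | [Na+].[O-]C(=O)CCCCO | intermediate (not isolated)
3 | tert-butyldimethylsilyl 5-(tert-butyldimethylsilyloxy)pentanoate | CC(C)(C)[Si](C)(C)OCCCCC(=O)O[Si](C)(C)C(C)(C)C | intermediate (not isolated)
4 | potassium 5-(tert-butyldimethylsilyloxy)pentanoate | [K+].[O-]C(=O)CCCCO[Si](C)(C)C(C)(C)C | intermediate (not isolated)
5 | 5-(tert-butyldimethylsilyloxy)pentanoic acid | OC(=O)CCCCO[Si](C)(C)C(C)(C)C | intermediate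
6 | (2E,6E,10E)-geranylgeraniol | CC(C)=CCC/C(C)=C/CC/C(C)=C/CC/C(C)=C/CO | starting material
7 | (2E,6E,10E)-geranylgeranyl 5-(tert-butyldimethylsilyloxy)pentanoate | CC(C)=CCC/C(C)=C/CC/C(C)=C/CC/C(C)=C/COC(=O)CCCCO[Si](C)(C)C(C)(C)C | intermediate
8 | Z(O) boron ketene acetal of 7 (side chain cis to O–B, boron in the (4S,5S)-diazaborolidine) | CC(C)=CCC/C(C)=C/CC/C(C)=C/CC/C(C)=C/CO/C(OB1N(S(=O)(=O)c2cc(cc(c2)C(F)(F)F)C(F)(F)F)[C@@H](c2ccccc2)[C@H](c2ccccc2)N1S(=O)(=O)c1cc(cc(c1)C(F)(F)F)C(F)(F)F)=C/CCCO[Si](C)(C)C(C)(C)C | intermediate (not isolated)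
9 | (4S,5S)-diazaborolidin-2-yl ester of acid 10 | CC(C)=CCC/C(C)=C/CC/C(C)=C/CC[C@@](C=C)(C)[C@H](CCCO[Si](C)(C)C(C)(C)C)C(=O)OB1N(S(=O)(=O)c2cc(cc(c2)C(F)(F)F)C(F)(F)F)[C@@H](c2ccccc2)[C@H](c2ccccc2)N1S(=O)(=O)c1cc(cc(c1)C(F)(F)F)C(F)(F)F | intermediate (not isolated)
10 | (2S,3R,6E,10E)-2-[3-(tert-butyldimethylsilyloxy)propyl]-3-ethenyl-3,7,11,15-tetramethylhexadeca-6,10,14-trienoic acid | CC(C)=CCC/C(C)=C/CC/C(C)=C/CC[C@@](C=C)(C)[C@H](CCCO[Si](C)(C)C(C)(C)C)C(=O)O | intermediate
11 | lithium salt of acid 10 | CC(C)=CCC/C(C)=C/CC/C(C)=C/CC[C@@](C=C)(C)[C@H](CCCO[Si](C)(C)C(C)(C)C)C(=O)O[Li] | intermediate (not isolated)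
12 | dilithium 1,1-diolate from 11 and methyllithium | CC(C)=CCC/C(C)=C/CC/C(C)=C/CC[C@@](C=C)(C)[C@H](CCCO[Si](C)(C)C(C)(C)C)C(C)(O[Li])O[Li] | intermediate (not isolated)
13 | (3S,4R,7E,11E)-3-[3-(tert-butyldimethylsilyloxy)propyl]-4-ethenyl-4,8,12,16-tetramethylheptadeca-7,11,15-trien-2-one | CC(C)=CCC/C(C)=C/CC/C(C)=C/CC[C@@](C=C)(C)[C@H](CCCO[Si](C)(C)C(C)(C)C)C(C)=O | intermediate
14 | (3S,4S)-4-[3-(tert-butyldimethylsilyloxy)propyl]-3-homofarnesyl-3-methylhexane-2,5-dione | CC(C)=CCC/C(C)=C/CC/C(C)=C/CC[C@@](C(C)=O)(C)[C@H](CCCO[Si](C)(C)C(C)(C)C)C(C)=O | intermediate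
15 | (3S,4S)-4-[3-(tert-butyldimethylsilyloxy)propyl]-3-homofarnesyl-3-methyl-2,5-bis(trimethylsilyloxy)hexa-1,5-diene | CC(C)=CCC/C(C)=C/CC/C(C)=C/CC[C@@](C(=C)O[Si](C)(C)C)(C)[C@H](CCCO[Si](C)(C)C(C)(C)C)C(=C)O[Si](C)(C)C | intermediate
16 | (2S,3S)-3-[3-(tert-butyldimethylsilyloxy)propyl]-2-homofarnesyl-2-methylcyclohexane-1,4-dione | CC(C)=CCC/C(C)=C/CC/C(C)=C/CC[C@@]1(C)[C@H](CCCO[Si](C)(C)C(C)(C)C)C(=O)CCC1=O | intermediate
17 | (2S,3S)-4-(dibromomethylidene)-3-[3-(tert-butyldimethylsilyloxy)propyl]-2-homofarnesyl-2-methylcyclohexan-1-one | CC(C)=CCC/C(C)=C/CC/C(C)=C/CC[C@@]1(C)[C@H](CCCO[Si](C)(C)C(C)(C)C)C(=C(Br)Br)CCC1=O | intermediate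
18 | (2S,3S,4Z)-4-(1-bromoethylidene)-3-[3-(tert-butyldimethylsilyloxy)propyl]-2-homofarnesyl-2-methylcyclohexan-1-one | CC(C)=CCC/C(C)=C/CC/C(C)=C/CC[C@@]1(C)[C@H](CCCO[Si](C)(C)C(C)(C)C)/C(=C(/C)Br)CCC1=O | intermediate
19 | (1S,2S,3S,4Z)-4-(1-bromoethylidene)-3-[3-(tert-butyldimethylsilyloxy)propyl]-2-homofarnesyl-1,2-dimethylcyclohexan-1-ol | CC(C)=CCC/C(C)=C/CC/C(C)=C/CC[C@@]1(C)[C@H](CCCO[Si](C)(C)C(C)(C)C)/C(=C(/C)Br)CC[C@]1(C)O | intermediate
20 | lithium alkoxide of 19 | CC(C)=CCC/C(C)=C/CC/C(C)=C/CC[C@@]1(C)[C@H](CCCO[Si](C)(C)C(C)(C)C)/C(=C(/C)Br)CC[C@]1(C)O[Li] | intermediate (not isolated)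
21 | alkenyllithium from 20 (Li in place of Br, lithium alkoxide at C6) | CC(C)=CCC/C(C)=C/CC/C(C)=C/CC[C@@]1(C)[C@H](CCCO[Si](C)(C)C(C)(C)C)/C(=C(/C)[Li])CC[C@]1(C)O[Li] | intermediate (not isolated)
22 | (2Z)-2-[(2R,3S,4S)-2-[3-(tert-butyldimethylsilyloxy)propyl]-4-hydroxy-3-homofarnesyl-3,4-dimethylcyclohexylidene]propanal | CC(C)=CCC/C(C)=C/CC/C(C)=C/CC[C@@]1(C)[C@H](CCCO[Si](C)(C)C(C)(C)C)/C(=C(/C)C=O)CC[C@]1(C)O | intermediate
23 | iridal, (2Z)-2-[(2R,3S,4S)-4-hydroxy-2-(3-hydroxypropyl)-3-homofarnesyl-3,4-dimethylcyclohexylidene]propanal | CC(C)=CCC/C(C)=C/CC/C(C)=C/CC[C@@]1(C)[C@H](CCCO)/C(=C(/C)C=O)CC[C@]1(C)O | target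

**Step count:** 12 steps in total; longest linear sequence 12 steps (from δ-valerolactone 1; 11 steps from geranylgeraniol 6).

**Steps most likely to fail**

Step 7. A chain alkene may be oxidised in competition, the enol ether radical cation may be captured by the nearest chain alkene, the enol ethers may solvolyse before they are oxidised, or the cyclised radical cation may fragment across C1–C2. The fallback replaces single-electron oxidation by a polar halogenation–alkylation sequence. It sets out from 15: MeLi (2.1 equiv, THF, 0 °C) cleaves both O–Si bonds to the regiodefined dilithium bis-enolate F1, in which no carbonyl group is left for an aldol closure. Iodine (1 equiv, −78 °C to rt) then iodinates one enolate terminus to the α-iodo ketone enolate F2, which closes the six-membered ring by intramolecular C-alkylation. The sequence comes back to the route at 16.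

Step 9. Oxidative addition may not discriminate enough between the two C–Br bonds, or the second bromide may also be methylated, and either would erode the alkene geometry. The fallback builds the enal by oxidative allylic transposition and needs no vinyl bromide. It sets out from 16: 2-propenylmagnesium bromide/CeCl3 (THF, −78 °C) adds to the less hindered C3 carbonyl to give the tertiary allylic alcohol F3 (the configuration of the new carbinol is of no consequence). MeLi/CeCl3 then adds to the C6 carbonyl, expected with the same facial preference as in step 10, to give the diol F4. Pyridinium chlorochromate, [C5H5NH][CrO3Cl], in CH2Cl2 (Babler–Dauben oxidative 1,3-transposition) converts the allylic carbinol into the enal. This gives 22, where the route is rejoined before step 12, together with its (E)-isomer F5, which would have to be separated by chromatography.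

Step 5. Hydroxypalladation of the neopentyl vinyl group may be slow, attack at the terminal carbon (aldehyde formation, assisted by the γ-carbonyl group) may compete, and the silyl ether may be lost on long reaction times. The fallback lets the carboxyl group deliver the oxygen and sets out from acid 10 (step 4 is then not used). Iodolactonisation (I2, NaHCO3, MeCN, 0 °C) closes a five-membered lactone on the internal vinyl carbon to give the iodolactone F6; the chain alkenes have no internal nucleophile. Bu3SnH/AIBN (benzene, 80 °C) removes the iodine to give the methyl lactone F7. MeLi (1 equiv, THF, −78 °C) opens it to the hydroxy ketone F8 (in equilibrium with its lactol). Dess–Martin periodinane oxidises the secondary alcohol and the sequence comes back to the route at 14.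

**Further compounds**
F1 | step 7 | dilithium bis-enolate corresponding to 15 | CC(C)=CCC/C(C)=C/CC/C(C)=C/CC[C@@](C(=C)O[Li])(C)[C@H](CCCO[Si](C)(C)C(C)(C)C)C(=C)O[Li]
F2 | step 7 | α-iodo ketone lithium enolate (iodine on the acetyl carbon next to C3) | CC(C)=CCC/C(C)=C/CC/C(C)=C/CC[C@@](C(=C)O[Li])(C)[C@H](CCCO[Si](C)(C)C(C)(C)C)C(=O)CI
F3 | step 9 | (2S,3S)-4-hydroxy-2-methyl-4-(prop-1-en-2-yl)-3-[3-(tert-butyldimethylsilyloxy)propyl]-2-homofarnesylcyclohexan-1-one (C4 epimers) | CC(C)=CCC/C(C)=C/CC/C(C)=C/CC[C@@]1(C)[C@H](CCCO[Si](C)(C)C(C)(C)C)C(O)(C(C)=C)CCC1=O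
F4 | step 9 | (1S,2S,3S)-1,2-dimethyl-4-(prop-1-en-2-yl)-3-[3-(tert-butyldimethylsilyloxy)propyl]-2-homofarnesylcyclohexane-1,4-diol (C4 epimers) | CC(C)=CCC/C(C)=C/CC/C(C)=C/CC[C@@]1(C)[C@H](CCCO[Si](C)(C)C(C)(C)C)C(O)(C(C)=C)CC[C@]1(C)O
F5 | step 9 | (2E)-isomer of 22 | CC(C)=CCC/C(C)=C/CC/C(C)=C/CC[C@@]1(C)[C@H](CCCO[Si](C)(C)C(C)(C)C)/C(=C(\C)C=O)CC[C@]1(C)O
F6 | step 5 | (3S,4S)-5-(iodomethyl)-4-methyl-3-[3-(tert-butyldimethylsilyloxy)propyl]-4-homofarnesyloxolan-2-one (C5 epimers) | CC(C)=CCC/C(C)=C/CC/C(C)=C/CC[C@@]1(C)[C@H](CCCO[Si](C)(C)C(C)(C)C)C(=O)OC1CI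
F7 | step 5 | (3S,4S)-4,5-dimethyl-3-[3-(tert-butyldimethylsilyloxy)propyl]-4-homofarnesyloxolan-2-one (C5 epimers) | CC(C)=CCC/C(C)=C/CC/C(C)=C/CC[C@@]1(C)[C@H](CCCO[Si](C)(C)C(C)(C)C)C(=O)OC1C
F8 | step 5 | (3S,4S)-5-hydroxy-4-methyl-3-[3-(tert-butyldimethylsilyloxy)propyl]-4-homofarnesylhexan-2-one (C5 epimers) | CC(C)=CCC/C(C)=C/CC/C(C)=C/CC[C@@](C(C)O)(C)[C@H](CCCO[Si](C)(C)C(C)(C)C)C(C)=O
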